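**Plan**

- Retrosynthesis: the three MOM ethers come off last. Ring C is then cut at O1–C2 and at C4–C4a, which leads back to one molecule, aryl glycidate 17, in which O1 is acylated by C4 and C2–C3 is an epoxide. Cutting that ester (O1–C4) gives ring-A iodophenol 7 and ring-B (R)-2-arylglycidic acid 16. Both prenyl C–C bonds go back to aryllithiums and prenyl bromide, and the C1'–C3 bond to a Suzuki coupling.
- Forward: rings A and B are bought as benzenes and each is prenylated by directed metalation between two ring oxygens. The three-carbon unit is coupled to ring B, epoxidised and oxidised. The halves are joined as an ester through O1, and ring C is closed last.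
- Enabling feature: in ring C, O1 and the acyl carbon C4 stand on neighbouring carbons C8a and C4a of ring A, and C3 bears oxygen next to C2. Ring C is therefore the isomer of an aryl glycidate by a 1,3-shift of C4 from O1 to C4a followed by attack of O1 on the epoxide CH2. O1 lies para to the C6 prenyl group on the local mirror plane of ring A, so C4a and C8 are equivalent until the iodine marks one of them.
- Stereochemistry: the only stereocentre, C3 (R), is set by Sharpless asymmetric epoxidation of allylic alcohol 14 with L-(+)-tartrate. No bond to C3 is broken afterwards; the change S → R in step 10 is a change of descriptor only.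

Key step: step 12

Remark: the stereocentre of the given SMILES is read as (3R) (priorities OH > C4 > C2 > aryl). Compounds 1, 8 and 12 are taken as commercial. Atom numbers are those of the chroman-4-one (O1, C2, C3, C4, C4a, C5–C8, C8a; ring B primed).

**Route**

Step 1
Reactants: 1 benzene-1,3,5-triol (phloroglucinol)
Product: 2 5-{[tri(propan-2-yl)silyl]oxy}benzene-1,3-diol
Conditions: TIPSCl (1 equiv), 1 (3 equiv), imidazole, DMF, 0 °C → rt
Reagents that add atoms: triisopropylsilyl chloride (TIPSCl), CC(C)[Si](Cl)(C(C)C)C(C)C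
Why: silyl ether formation on one of three equivalent phenols of a threefold-symmetric triol, with 1 in excess so that monosilylation should dominate and unreacted 1 is washed out with water.

Step 2
Reactants: 2 5-{[tri(propan-2-yl)silyl]oxy}benzene-1,3-diol
Product: 3 [3,5-bis(methoxymethoxy)phenoxy]tri(propan-2-yl)silane
Conditions: MOMCl, i-Pr2NEt, CH2Cl2, 0 °C → rt
Reagents that add atoms: chloromethyl methyl ether (MOMCl), COCCl
Why: Williamson-type O-alkylation of both remaining phenols with the reactive α-chloro ether under amine base, to which the aryl TIPS ether is inert.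

Step 3
Reactants: 3 [3,5-bis(methoxymethoxy)phenoxy]tri(propan-2-yl)silane
Product: 5 [3,5-bis(methoxymethoxy)-4-(3-methylbut-2-en-1-yl)phenoxy]tri(propan-2-yl)silane, via aryllithium 4 (not isolated)
Conditions: n-BuLi, THF, 0 °C; then CuI (10 mol %), prenyl bromide, −78 °C → rt
Reagents that add atoms: 1-bromo-3-methylbut-2-ene (prenyl bromide), CC(C)=CCBr
Why: directed ortho-metalation should take place only at the carbon flanked by the two chelating OMOM groups (the bulky, non-coordinating OTIPS group shields its own neighbours), and the aryllithium is allylated at the unsubstituted terminus of prenyl bromide under copper catalysis.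

Step 4
Reactants: 5 [3,5-bis(methoxymethoxy)-4-(3-methylbut-2-en-1-yl)phenoxy]tri(propan-2-yl)silane
Product: 6 3,5-bis(methoxymethoxy)-4-(3-methylbut-2-en-1-yl)phenol
Conditions: TBAF, THF, 0 °C
Reagents that add atoms: none
Why: fluoride-induced cleavage of the aryl silyl ether, driven by the Si–F bond, leaves the MOM ethers and the prenyl group untouched.

Step 5
Reactants: 6 3,5-bis(methoxymethoxy)-4-(3-methylbut-2-en-1-yl)phenol
Product: 7 2-iodo-3,5-bis(methoxymethoxy)-4-(3-methylbut-2-en-1-yl)phenol
Conditions: NIS (1.0 equiv), CH2Cl2, −40 → 0 °C, dark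
Reagents that add atoms: N-iodosuccinimide (NIS), O=C1CCC(=O)N1I
Why: electrophilic aromatic iodination ortho to the free hydroxyl, where the two ortho carbons are equivalent by the mirror plane through O1 and the prenyl-bearing carbon, the para position is blocked, and the phenol ring should react far faster than the trisubstituted alkene, so one equivalent of NIS at low temperature should give the mono-iodide.

Step 6
Reactants: 8 4-bromo-3-methoxyphenol
Product: 9 1-bromo-2-methoxy-4-(methoxymethoxy)benzene
Conditions: MOMCl, i-Pr2NEt, CH2Cl2, 0 °C → rt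
Reagents that add atoms: chloromethyl methyl ether (MOMCl), COCCl
Why: Williamson-type O-alkylation of the phenol installs the group that later directs metalation and protects the 4'-oxygen.

Step 7
Reactants: 9 1-bromo-2-methoxy-4-(methoxymethoxy)benzene
Product: 11 1-bromo-2-methoxy-4-(methoxymethoxy)-3-(3-methylbut-2-en-1-yl)benzene, via aryllithium 10 (not isolated)
Conditions: LiTMP (from n-BuLi, 2,2,6,6-tetramethylpiperidine), THF, −78 °C; then CuI (10 mol %), prenyl bromide, −78 → 0 °C
Reagents that add atoms: 1-bromo-3-methylbut-2-ene (prenyl bromide), CC(C)=CCBr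
Why: directed ortho-metalation with a lithium amide (no bromine–lithium exchange) at the carbon between OMe and OMOM, which is meta to bromine so that no aryne can form, followed by copper-catalysed allylation with prenyl bromide.

Step 8
Reactants: 11 1-bromo-2-methoxy-4-(methoxymethoxy)-3-(3-methylbut-2-en-1-yl)benzene; 12 2-bromoprop-2-en-1-ol
Product: 14 2-[2-methoxy-4-(methoxymethoxy)-3-(3-methylbut-2-en-1-yl)phenyl]prop-2-en-1-ol, via arylboronate 13 (not isolated)
Conditions: B2pin2, Pd(dppf)Cl2 (cat.), KOAc, 1,4-dioxane, 90 °C; then 12, aq. K3PO4, 80 °C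
Reagents that add atoms: none
Why: Miyaura borylation of the aryl bromide and Suzuki–Miyaura coupling of the boronate with the vinylic bromide of 12 in the same flask, both palladium cycles tolerating free hydroxyl, MOM ether and prenyl group.

Step 9
Reactants: 14 2-[2-methoxy-4-(methoxymethoxy)-3-(3-methylbut-2-en-1-yl)phenyl]prop-2-en-1-ol
Product: 15 [(2S)-2-[2-methoxy-4-(methoxymethoxy)-3-(3-methylbut-2-en-1-yl)phenyl]oxiran-2-yl]methanol
Conditions: Ti(OiPr)4 (cat.), L-(+)-diethyl tartrate, t-BuOOH, 4 Å MS, CH2Cl2, −25 °C
Reagents that add atoms: tert-butyl hydroperoxide, CC(C)(C)OO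
Why: Sharpless asymmetric epoxidation, in which the allylic hydroxyl binds titanium so that only this alkene (not the prenyl group) is epoxidised and L-(+)-tartrate should deliver oxygen to the face that sets the (S) configuration at the new quaternary carbon (the same facial sense as in the epoxidation of 2-methylprop-2-en-1-ol to (S)-2-methylglycidol).

Step 10
Reactants: 15 [(2S)-2-[2-methoxy-4-(methoxymethoxy)-3-(3-methylbut-2-en-1-yl)phenyl]oxiran-2-yl]methanol
Product: 16 (2R)-2-[2-methoxy-4-(methoxymethoxy)-3-(3-methylbut-2-en-1-yl)phenyl]oxirane-2-carboxylic acid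
Conditions: TEMPO (cat.), PhI(OAc)2, MeCN/aq. pH 7 phosphate buffer, 0 °C → rt
Reagents that add atoms: water, O
Why: oxoammonium (TEMPO) oxidation of the primary alcohol through the aldehyde hydrate to the acid under near-neutral conditions that spare epoxide, MOM ether and prenyl group, the stereocentre being untouched and its descriptor changing from S to R only because CO2H outranks the ring CH2.

Step 11
Reactants: 16 (2R)-2-[2-methoxy-4-(methoxymethoxy)-3-(3-methylbut-2-en-1-yl)phenyl]oxirane-2-carboxylic acid; 7 2-iodo-3,5-bis(methoxymethoxy)-4-(3-methylbut-2-en-1-yl)phenol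
Product: 17 2-iodo-3,5-bis(methoxymethoxy)-4-(3-methylbut-2-en-1-yl)phenyl (2R)-2-[2-methoxy-4-(methoxymethoxy)-3-(3-methylbut-2-en-1-yl)phenyl]oxirane-2-carboxylate
Conditions: DIC, DMAP (cat.), CH2Cl2, 0 °C → rt
Reagents that add atoms: none
Why: Steglich esterification (carbodiimide, DMAP) joins the two halves through O1 under neutral conditions compatible with the epoxide and the aryl iodide.

Step 12
Reactants: 17 2-iodo-3,5-bis(methoxymethoxy)-4-(3-methylbut-2-en-1-yl)phenyl (2R)-2-[2-methoxy-4-(methoxymethoxy)-3-(3-methylbut-2-en-1-yl)phenyl]oxirane-2-carboxylate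
Product: 20 (3R)-3-hydroxy-3-[2-methoxy-4-(methoxymethoxy)-3-(3-methylbut-2-en-1-yl)phenyl]-5,7-bis(methoxymethoxy)-6-(3-methylbut-2-en-1-yl)-2,3-dihydro-4H-chromen-4-one, via aryllithium 18 (not isolated), via lithium phenoxide 19 (not isolated)
Conditions: t-BuLi (2.05 equiv), THF, −95 °C; then DMPU, −78 → 23 °C; aq. NH4Cl
Reagents that add atoms: none
Why: Proposed new method: iodine–lithium exchange in 17 should give aryllithium 18, whose C–Li carbon adds to the neighbouring ester carbonyl through a four-membered tetrahedral intermediate that collapses with cleavage of the ester C–O bond (anionic ortho-Fries 1,3-O→C acyl shift, forming C4–C4a and freeing O1 as lithium phenoxide 19), and once DMPU has loosened the lithium chelate this phenoxide should open the epoxide at its CH2 carbon (forming O1–C2 and the tertiary alkoxide, protonated on work-up). The closest known reaction types are the halogen–lithium-exchange-triggered anionic Fries rearrangement of ortho-haloaryl esters and the base-mediated cyclisation of 2'-hydroxychalcone epoxides to 3-hydroxychromanones (Algar–Flynn–Oyamada manifold); new are the glycidate as the migrating acyl group and the coupling of both events in one flask. Ring C closes by a 6-endo-tet attack on the epoxide, in which both epoxide carbons end up in the new ring, while the four-membered ring of the acyl shift is only transient. No stereocentre is created: C3 is carried in from 17 and none of its four bonds is broken (the epoxide C3–O bond becomes the C3–OH bond), so (R) is retained. The step needs (a) exchange and acyl shift to outrun addition of t-BuLi to the ester and attack of the aryllithium on the epoxide, which the iodide, the low temperature and the proximity of the carbonyl should secure, and (b) 6-endo attack at primary C2 instead of 5-exo attack at C3, which the fully substituted nature of C3 under acid-free SN2 conditions and the fact that O1 is the only unprotected oxygen nucleophile should secure, while the iodine fixes which ring-A carbon becomes C4a.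

Step 13
Reactants: 20 (3R)-3-hydroxy-3-[2-methoxy-4-(methoxymethoxy)-3-(3-methylbut-2-en-1-yl)phenyl]-5,7-bis(methoxymethoxy)-6-(3-methylbut-2-en-1-yl)-2,3-dihydro-4H-chromen-4-one
Product: 21 (3R)-3,5,7-trihydroxy-3-[4-hydroxy-2-methoxy-3-(3-methylbut-2-en-1-yl)phenyl]-6-(3-methylbut-2-en-1-yl)-2,3-dihydro-4H-chromen-4-one
Conditions: 3 M aq. HCl, MeOH, 45 °C
Reagents that add atoms: none
Why: acid-catalysed acetal exchange with methanol should remove the three MOM groups as dimethoxymethane under the mild conditions customary for prenylated polyphenols, without involving the stereocentre at C3.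

**Compound list**

1 | benzene-1,3,5-triol (phloroglucinol) | Oc1cc(O)cc(O)c1 | starting material
2 | 5-{[tri(propan-2-yl)silyl]oxy}benzene-1,3-diol | CC(C)[Si](Oc1cc(O)cc(O)c1)(C(C)C)C(C)C | intermediate
3 | [3,5-bis(methoxymethoxy)phenoxy]tri(propan-2-yl)silane | COCOc1cc(OCOC)cc(O[Si](C(C)C)(C(C)C)C(C)C)c1 | intermediate
4 | {2,6-bis(methoxymethoxy)-4-[tri(propan-2-yl)silyloxy]phenyl}lithium | COCOc1cc(O[Si](C(C)C)(C(C)C)C(C)C)cc(OCOC)c1[Li] | intermediate
5 | [3,5-bis(methoxymethoxy)-4-(3-methylbut-2-en-1-yl)phenoxy]tri(propan-2-yl)silane | COCOc1cc(O[Si](C(C)C)(C(C)C)C(C)C)cc(OCOC)c1CC=C(C)C | intermediate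
6 | 3,5-bis(methoxymethoxy)-4-(3-methylbut-2-en-1-yl)phenol | COCOc1cc(O)cc(OCOC)c1CC=C(C)C | intermediate
7 | 2-iodo-3,5-bis(methoxymethoxy)-4-(3-methylbut-2-en-1-yl)phenol | COCOc1cc(O)c(I)c(OCOC)c1CC=C(C)C | intermediate
8 | 4-bromo-3-methoxyphenol | COc1cc(O)ccc1Br | starting material
9 | 1-bromo-2-methoxy-4-(methoxymethoxy)benzene | COCOc1ccc(Br)c(OC)c1 | intermediate
10 | [3-bromo-2-methoxy-6-(methoxymethoxy)phenyl]lithium | COCOc1ccc(Br)c(OC)c1[Li] | intermediate
11 | 1-bromo-2-methoxy-4-(methoxymethoxy)-3-(3-methylbut-2-en-1-yl)benzene | COCOc1ccc(Br)c(OC)c1CC=C(C)C | intermediate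
12 | 2-bromoprop-2-en-1-ol | OCC(Br)=C | starting material
13 | 2-[2-methoxy-4-(methoxymethoxy)-3-(3-methylbut-2-en-1-yl)phenyl]-4,4,5,5-tetramethyl-1,3,2-dioxaborolane | COCOc1ccc(B2OC(C)(C)C(C)(C)O2)c(OC)c1CC=C(C)C | intermediate
14 | 2-[2-methoxy-4-(methoxymethoxy)-3-(3-methylbut-2-en-1-yl)phenyl]prop-2-en-1-ol | COCOc1ccc(C(=C)CO)c(OC)c1CC=C(C)C | intermediate
15 | [(2S)-2-[2-methoxy-4-(methoxymethoxy)-3-(3-methylbut-2-en-1-yl)phenyl]oxiran-2-yl]methanol | COCOc1ccc([C@@]2(CO2)CO)c(OC)c1CC=C(C)C | intermediate
16 | (2R)-2-[2-methoxy-4-(methoxymethoxy)-3-(3-methylbut-2-en-1-yl)phenyl]oxirane-2-carboxylic acid | COCOc1ccc([C@@]2(CO2)C(=O)O)c(OC)c1CC=C(C)C | intermediate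
17 | 2-iodo-3,5-bis(methoxymethoxy)-4-(3-methylbut-2-en-1-yl)phenyl (2R)-2-[2-methoxy-4-(methoxymethoxy)-3-(3-methylbut-2-en-1-yl)phenyl]oxirane-2-carboxylate | COCOc1ccc([C@@]2(CO2)C(=O)Oc2cc(OCOC)c(CC=C(C)C)c(OCOC)c2I)c(OC)c1CC=C(C)C | intermediate
18 | 2-lithio-3,5-bis(methoxymethoxy)-4-(3-methylbut-2-en-1-yl)phenyl (2R)-2-[2-methoxy-4-(methoxymethoxy)-3-(3-methylbut-2-en-1-yl)phenyl]oxirane-2-carboxylate | COCOc1ccc([C@@]2(CO2)C(=O)Oc2cc(OCOC)c(CC=C(C)C)c(OCOC)c2[Li])c(OC)c1CC=C(C)C | intermediate
19 | lithium 2-{[(2R)-2-[2-methoxy-4-(methoxymethoxy)-3-(3-methylbut-2-en-1-yl)phenyl]oxiran-2-yl]carbonyl}-3,5-bis(methoxymethoxy)-4-(3-methylbut-2-en-1-yl)phenolate | COCOc1ccc([C@@]2(CO2)C(=O)c2c(O[Li])cc(OCOC)c(CC=C(C)C)c2OCOC)c(OC)c1CC=C(C)C | intermediate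
20 | (3R)-3-hydroxy-3-[2-methoxy-4-(methoxymethoxy)-3-(3-methylbut-2-en-1-yl)phenyl]-5,7-bis(methoxymethoxy)-6-(3-methylbut-2-en-1-yl)-2,3-dihydro-4H-chromen-4-one | COCOc1ccc([C@@]2(O)COc3cc(OCOC)c(CC=C(C)C)c(OCOC)c3C2=O)c(OC)c1CC=C(C)C | intermediate
21 | (3R)-3,5,7-trihydroxy-3-[4-hydroxy-2-methoxy-3-(3-methylbut-2-en-1-yl)phenyl]-6-(3-methylbut-2-en-1-yl)-2,3-dihydro-4H-chromen-4-one | COc1c([C@@]2(O)COc3cc(O)c(CC=C(C)C)c(O)c3C2=O)ccc(O)c1CC=C(C)C | target

**Totals**

Total step count: 13.
Longest linear sequence: 8 steps (from 8 through steps 6–13; the ring-A branch from 1, steps 1–5 and 11–13, is equally long).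

**Steps most likely to fail**

Step 12 (proposed new method). Two processes may go wrong. t-BuLi may add to the aryl ester before the iodine–lithium exchange is complete. The lithium-chelated phenoxide may also open the epoxide sluggishly or in the wrong sense (5-exo attack at C3, or lithium-assisted ionisation at the benzylic carbon with loss of configuration). The fallback uses known chemistry, sets out from 16 and 7, and makes the two bonds one after the other. Acid 16 is condensed with N,O-dimethylhydroxylamine hydrochloride (EDC·HCl, HOBt, i-Pr2NEt, CH2Cl2) to the Weinreb amide (2R)-N-methoxy-2-[2-methoxy-4-(methoxymethoxy)-3-(3-methylbut-2-en-1-yl)phenyl]-N-methyloxirane-2-carboxamide F1. The phenoxide of 7 (K2CO3, DMF, 60 °C) should open the epoxide of F1 at its CH2 carbon (Williamson-type epoxide opening, forming O1–C2) to give (2R)-2-hydroxy-3-[2-iodo-3,5-bis(methoxymethoxy)-4-(3-methylbut-2-en-1-yl)phenoxy]-N-methoxy-2-[2-methoxy-4-(methoxymethoxy)-3-(3-methylbut-2-en-1-yl)phenyl]-N-methylpropanamide F2. F2 is deprotonated at the tertiary hydroxyl with LiHMDS and treated with t-BuLi (THF, −78 °C). The aryllithium formed by iodine–lithium exchange should close onto the Weinreb amide (Parham cyclisation, forming C4–C4a), and the sequence comes back to the route at 20.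

Step 9. Facial discrimination may be incomplete with a 1,1-disubstituted allylic alcohol, and the titanium alkoxide medium may open the electron-rich benzylic epoxide once it has formed. The fallback replaces asymmetric catalysis by resolution and sets out from 14. Hydroxyl-directed epoxidation with VO(acac)2 (cat.) and t-BuOOH in CH2Cl2 at 0 °C, still selective for the allylic alkene over the prenyl group, should give the racemic epoxy alcohol {2-[2-methoxy-4-(methoxymethoxy)-3-(3-methylbut-2-en-1-yl)phenyl]oxiran-2-yl}methanol F3. Its enantiomers are separated by preparative chromatography on a chiral stationary phase, and the (S) enantiomer is 15, where the route is rejoined.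

Step 13. Acid may promote ionisation at C3 with loss of water towards the isoflavone, and it may catalyse cyclisation of the prenyl groups onto the freed ortho phenols. The fallback avoids protic acid and sets out from 20. Treatment with Et3SiOTf and 2,2'-bipyridyl (CH2Cl2, 0 °C) should exchange each aryl MOM ether for an aryl triethylsilyl ether and silylate the tertiary hydroxyl, giving (3R)-3-[2-methoxy-3-(3-methylbut-2-en-1-yl)-4-(triethylsilyloxy)phenyl]-6-(3-methylbut-2-en-1-yl)-3,5,7-tris(triethylsilyloxy)-2,3-dihydro-4H-chromen-4-one F4. Buffered fluoride (TBAF/AcOH, THF, 0 °C) should then remove all four silyl groups and arrive at 21.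

**Further compounds**

F1 | step 12 | (2R)-N-methoxy-2-[2-methoxy-4-(methoxymethoxy)-3-(3-methylbut-2-en-1-yl)phenyl]-N-methyloxirane-2-carboxamide | COCOc1ccc([C@@]2(CO2)C(=O)N(C)OC)c(OC)c1CC=C(C)C
F2 | step 12 | (2R)-2-hydroxy-3-[2-iodo-3,5-bis(methoxymethoxy)-4-(3-methylbut-2-en-1-yl)phenoxy]-N-methoxy-2-[2-methoxy-4-(methoxymethoxy)-3-(3-methylbut-2-en-1-yl)phenyl]-N-methylpropanamide | COCOc1ccc([C@@](O)(COc2cc(OCOC)c(CC=C(C)C)c(OCOC)c2I)C(=O)N(C)OC)c(OC)c1CC=C(C)C
F3 | step 9 | racemic {2-[2-methoxy-4-(methoxymethoxy)-3-(3-methylbut-2-en-1-yl)phenyl]oxiran-2-yl}methanol | COCOc1ccc(C2(CO2)CO)c(OC)c1CC=C(C)C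
F4 | step 13 | (3R)-3-[2-methoxy-3-(3-methylbut-2-en-1-yl)-4-(triethylsilyloxy)phenyl]-6-(3-methylbut-2-en-1-yl)-3,5,7-tris(triethylsilyloxy)-2,3-dihydro-4H-chromen-4-one | CC[Si](CC)(CC)Oc1ccc([C@@]2(O[Si](CC)(CC)CC)COc3cc(O[Si](CC)(CC)CC)c(CC=C(C)C)c(O[Si](CC)(CC)CC)c3C2=O)c(OC)c1CC=C(C)C
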